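## The problem

The target is a monocyclic cyclohexane substituted on five of its six carbons. With the ring numbered C1 (Cl, CH3), C2 (Cl), C3, C4 (Br), C5 (CH3, (E)-2-bromoethenyl), C6, it has four stereocentres, two of them fully substituted and 1,3-related across C6. The two chlorines, the bromine and the bromoethenyl group lie on one face and both methyl groups on the other. The C1/C2 dichloride is therefore cis, a formal syn addition to a C1=C2 alkene that molecular chlorine does not give, and the C4 bromine is cis to the bromoethenyl group. C4 and C5 are adjacent and can be set early under reagent control; an oxygen on C4 can then decide the face on which C1 and C2 are functionalised. The halogens are the fragile part: the tertiary chloride ionises and eliminates, the secondary bromide sits next to a quaternary carbon, and the bromoalkene tolerates neither organometallic reagents nor ozone or peracids. Halogenation therefore comes late and the bromoalkene last. The enabling feature is that a C1=C2 alkene and a vinyl group on C5 are exactly the two alkenes released when a 1-methylcyclobutene made of C1, C6, C5 and the inner vinyl carbon is opened by an alkylidene at the end of a C4–C3–C2 chain on C5.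

## Retrosynthesis

**19 to 17 and 18.** The C=C bond of the bromoethenyl group is cut (Takai olefination of aldehyde 17 with bromoform 18). Carrying the bromoalkene through earlier steps would expose it to ozone, peracid and phosphorus halides, and cross-metathesis on a vinyl group attached to a quaternary carbon is unpromising. Aldehyde 17 has no α-hydrogen, so it cannot epimerise. The forward step must be E-selective on a hindered aldehyde and leave three alkyl halides alone.

**17 to 15.** The formyl carbon is traced back to the inner carbon of a vinyl group (ozonolysis). The vinyl group is what the key step delivers. The cut fixes the order of events: the ring alkene must already be consumed when ozone is used.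

**15 to 14.** The C4–Br bond is cut to a C4–O bond of opposite configuration. The substitution is placed here for three reasons:
- in 14 both methyl groups are equatorial and the C4–O bond is locked axial, the geometry from which hindered alkoxyphosphonium ions are displaced with inversion;
- C3 is no longer allylic, so elimination is not assisted;
- the hydroxyl has by then served as a directing group.

**14 to 13, 12 and 11.** Both C–Cl bonds are cut back to an epoxide on the opposite ring face. Chlorine addition would give the trans dichloride, and catalytic syn-dichlorination is established only for 1,2-disubstituted alkenes. An epoxide can instead be converted with inversion at both carbons, chloride entering first at the tertiary C1 and then at C2. The C4 hydroxyl is masked as acetate 12 during this step and released from 13 afterwards, because the chlorophosphorane would otherwise substitute it. The precursor 11 has two C–O bonds in place of two C–Cl bonds and the same carbon skeleton.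

**11 to 10.** The epoxide is cut to the C1=C2 alkene. The C4 hydroxyl of 10 lies on the face of the C5 methyl group, which is the face the epoxide must occupy, so a hydroxyl-directed epoxidation transfers the C4/C5 stereochemistry to C1/C2. A peracid on a protected alcohol would have to rely on a weak steric bias.

**10 to 9 (key disconnection).** The C1=C2 bond and the vinyl C=C bond are exchanged for the cyclobutene C=C bond and a terminal alkene. Precursor 9 is an isomer of 10 with a four-membered instead of a six-membered ring and the same two stereocentres. A Diels–Alder route with isoprene would place the two methyl-bearing carbons 1,4, not 1,3. The forward reaction must close the six-membered ring onto the methyl-bearing cyclobutene carbon and not oligomerise. The hydroxyl is left free because the catalyst tolerates it and the next step needs it.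

**9 to 6 and 7.** The C3–C4 bond is cut (allylboration of aldehyde 6 with borane 7). Reagent control sets C4 independently of the neighbouring quaternary centre, whose substituents differ too little to direct the addition. It also turns any minor enantiomer of 6 into a separable diastereomer.

**6 to 5, then to 3 and 4, then to 1.** The aldehyde comes from ester 5 by partial reduction. The ring methyl comes from an iron-catalysed coupling of enol triflate 3 with methylmagnesium bromide 4, which fixes the double bond position. Triflate 3 comes from the achiral, commercial keto ester 1 by enantioselective deprotonation, which creates the quaternary stereocentre by distinguishing two enantiotopic methylene groups.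

## Roads not taken

**Alternative 1:** The cut is the C5–CH3 bond, made as a C5–CH2Si bond from a silicon tether on the C4 oxygen. The enone A2 carries a (bromomethyl)dimethylsilyl ether on C4. Under tin hydride chain conditions its α-silyl radical would add to C5 and give the cis-fused siloxane ketone A1; protodesilylation would later reveal the methyl group.
- Merits: the tether can only deliver the methyl group cis to the C4 oxygen, the relationship an invertive bromination needs. In this respect the road is more secure than the chosen plan, where the C4/C5 relationship rests on two separate reagent-controlled steps. The CH2O group on C5 is at a convenient oxidation level.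
- Weak points: C1 arrives as a ketone, so the C1 methyl and a C1=C2 alkene must still be made by addition and dehydration, which can also give the C1=C6 or exocyclic isomers. An enantiopure 4-hydroxycyclohexenone is needed first, and stoichiometric tin and two silicon operations add steps.
- Comparison: against the better stereochemical guarantee, the chosen plan has a shorter path to alkene 10 with the double bond fixed at C1=C2 and no tin. The halogenation problems are the same on both roads.

**Alternative 2:** The cut is C2–C3, made as the alkene of a cyclohexenone. The diketo aldehyde A4, available in one conjugate addition, would be cyclised by a chiral secondary amine that converts one of its two diastereotopic acetyl groups into an enamine; attack on the aldehyde and dehydration give A3.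
- Merits: this is the cheapest and shortest access to a six-membered ring with the C5 quaternary centre and a C4 carbonyl, without metals or protecting groups. In step count to a ring it beats the chosen plan.
- Weak points: selecting between diastereotopic nucleophilic acetyl groups has little direct precedent, and the epimerisable methyl-bearing carbon of A4 complicates it. In A3 the alkene is at C2=C3 and C1 is a CH(CH3) centre, so C1 must be re-functionalised to carry chlorine. The acetyl group has to be turned into a bromoethenyl group by a multi-step detour. Reduction of the C4 ketone must also give the alcohol cis to the C5 methyl group.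
- Comparison: the chosen plan is longer to the ring. It offers the alkene in the right place, a vinyl group one ozonolysis away from the olefination precursor, and reagent-controlled absolute configuration.

**Alternative 3:** The cuts are C5–C4 and C6–C1 (Diels–Alder). Methacrolein A6, activated by a chiral cationic oxazaborolidine, would add to the silyloxydiene A7 with ortho regiochemistry to give the endo adduct A5.
- Merits: one catalytic step builds the ring, the quaternary C5 with a formyl group already at the oxidation level of the final olefination, and an oxygen at C4. In convergence, atom economy and precedent for the ring-forming step this road is better than the chosen one.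
- Weak points: in A5 the C4 oxygen is cis to the formyl group, so a single inversion would place bromine trans to the bromoethenyl group; a net retention at a neopentyl centre would be needed. The alkene is at C2=C3 and C1 is a CH(CH3) stereocentre, so the tertiary chloride requires moving the double bond to C1=C2 through an allylic silyl ether that is prone to elimination.
- Comparison: the chosen plan has the alkene at C1=C2 from the start and a C4 oxygen that needs only one inversion. It pays with a linear preparation of cyclobutene 9 and a less tested ring-forming step.

Key step: step 5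

Assumption: the enantiomer of the amide in step 1 is chosen so that (S)-3 is formed; the sense of induction is to be established by correlation.
Assumption: borane 7 is the antipode of B-allyldiisopinocampheylborane that adds to the Re face of aldehydes, taken to be the dextrorotatory reagent from (−)-α-pinene, used as a commercial solution.

## Route

Step 1
Reactants: 1 methyl 1-methyl-3-oxocyclobutane-1-carboxylate
Product: 3 methyl (1S)-1-methyl-3-[(trifluoromethanesulfonyl)oxy]cyclobut-2-ene-1-carboxylate, via lithium enolate 2 (not isolated)
Conditions: C2-symmetric lithium bis(1-phenylethyl)amide (from the amine and n-BuLi) in the antipode that leads to (S)-3, LiCl, THF, −100 to −78 °C; then N-(5-chloropyridin-2-yl)bis(trifluoromethanesulfonimide), −78 °C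
Reagents that add atoms: N-(5-chloropyridin-2-yl)bis(trifluoromethanesulfonimide) (Comins' reagent), Clc1ccc(N(S(=O)(=O)C(F)(F)F)S(=O)(=O)C(F)(F)F)nc1
Why: Enantioselective deprotonation of a prochiral 3,3-disubstituted cyclobutanone by a C2-symmetric chiral lithium amide distinguishes the two enantiotopic α-methylene groups and so fixes the quaternary centre; O-sulfonylation of enolate 2 then gives the cyclobutenyl triflate, the ester having no α-hydrogen. Any shortfall in enantiomeric purity is corrected in step 4, where the minor enantiomer becomes a separable diastereomer.

Step 2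
Reactants: 3 methyl (1S)-1-methyl-3-[(trifluoromethanesulfonyl)oxy]cyclobut-2-ene-1-carboxylate; 4 methylmagnesium bromide
Product: 5 methyl (1S)-1,3-dimethylcyclobut-2-ene-1-carboxylate
Conditions: MeMgBr, Fe(acac)3 (5 mol%), THF/NMP, −30 °C
Reagents that add atoms: methylmagnesium bromide (4), C[Mg]Br
Why: Iron-catalysed Kumada-type cross-coupling of an alkenyl triflate with a methyl Grignard reagent is much faster at low temperature than addition to the hindered α-quaternary ester; the stereocentre is not involved.

Step 3
Reactants: 5 methyl (1S)-1,3-dimethylcyclobut-2-ene-1-carboxylate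
Product: 6 (1S)-1,3-dimethylcyclobut-2-ene-1-carbaldehyde
Conditions: iBu2AlH (1.1 equiv), CH2Cl2, −78 °C; aqueous potassium sodium tartrate
Reagents that add atoms: none
Why: Partial reduction of an ester with iBu2AlH: the tetrahedral aluminium hemiacetal of this α-quaternary ester should persist at −78 °C and release the aldehyde only on work-up; the aldehyde cannot epimerise and, being volatile, is carried on as a solution.

Step 4
Reactants: 6 (1S)-1,3-dimethylcyclobut-2-ene-1-carbaldehyde; 7 (+)-B-allyldiisopinocampheylborane
Product: 9 (1R)-1-[(1S)-1,3-dimethylcyclobut-2-en-1-yl]but-3-en-1-ol, via borinate ester 8 (not isolated)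
Conditions: (+)-Ipc2B(allyl), Et2O, −78 °C; then NaOH, H2O2, 0 °C to rt
Reagents that add atoms: (+)-B-allyldiisopinocampheylborane (7), C=CCB([C@H]1C[C@H]2C[C@@H]([C@@H]1C)C2(C)C)[C@H]1C[C@H]2C[C@@H]([C@@H]1C)C2(C)C
Why: Brown allylboration: the reagent delivers allyl to the Re face of the aldehyde through a chair-like six-membered transition state under reagent control and sets the (R)-carbinol (C4); the minor enantiomer of 6 gives a diastereomer that is removed by chromatography, and alkaline peroxide cleaves borinate 8.

Step 5
Reactants: 9 (1R)-1-[(1S)-1,3-dimethylcyclobut-2-en-1-yl]but-3-en-1-ol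
Product: 10 (1R,6S)-6-ethenyl-4,6-dimethylcyclohex-3-en-1-ol
Conditions: second-generation Grubbs catalyst (5 mol%), toluene (0.01 M), 50 °C, argon; after consumption of 9, ethylene (1 atm), 40 °C
Reagents that add atoms: none
Why: Ring-rearrangement metathesis: the catalyst initiates at the monosubstituted terminal alkene of 9, the alkylidene adds across the tethered cyclobutene with its carbon on the methyl-bearing ring carbon and ruthenium on the ring CH, and cycloreversion of the ruthenacyclobutane cleaves the four-membered ring while forming the C1=C2 bond. The ring that closes is the cyclohexene (C2–C3–C4–C5–C6–C1), by ring-closing metathesis in a bridging mode in which the alkylidene reaches the far alkene carbon across the cyclobutene through a bicyclo[3.1.1]heptane-like ruthenacycle. The neopentyl-type alkylidene left on the old ring CH takes a methylidene from the terminal alkene of the next substrate molecule, which gives the vinyl group on C5 and a new substrate alkylidene, so the process is a chain isomerisation driven by roughly 30 kcal/mol of cyclobutene strain. The closest known reaction type is the ring-opening/ring-closing cascade of cyclobutenes and other strained cycloalkenes that carry an alkenyl side chain. No stereocentre is formed and neither existing one is touched; the free homoallylic hydroxyl is tolerated by the catalyst. The step needs selectivity for the six-membered closure over the fused five-membered one and over oligomerisation: the first should follow from the reluctance of ruthenium to end on a disubstituted carbene carbon and from initiation at the only unhindered alkene, the second from dilution. Ethylene is withheld until 9 is consumed so that no methylidene carrier opens the cyclobutene first; the final purge cuts cross-metathesis dimers back to monomer, and the trisubstituted cyclohexene is inert to further metathesis.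

Step 6
Reactants: 10 (1R,6S)-6-ethenyl-4,6-dimethylcyclohex-3-en-1-ol
Product: 11 (1S,3R,4S,6R)-4-ethenyl-4,6-dimethyl-7-oxabicyclo[4.1.0]heptan-3-ol
Conditions: VO(acac)2 (3 mol%), t-BuOOH, CH2Cl2, 0 °C to rt
Reagents that add atoms: tert-butyl hydroperoxide, CC(C)(C)OO
Why: Hydroxyl-directed epoxidation of a cyclohex-3-en-1-ol: the vanadium alkoxide of the pseudoaxial homoallylic hydroxyl delivers oxygen to its own face and should give the cis-epoxy alcohol, which sets C1 and C2; the electron-rich trisubstituted ring alkene reacts far faster than the monosubstituted vinyl group.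

Step 7
Reactants: 11 (1S,3R,4S,6R)-4-ethenyl-4,6-dimethyl-7-oxabicyclo[4.1.0]heptan-3-ol
Product: 12 (1S,3R,4S,6R)-4-ethenyl-4,6-dimethyl-7-oxabicyclo[4.1.0]heptan-3-yl acetate
Conditions: Ac2O, DMAP, pyridine, CH2Cl2, rt
Reagents that add atoms: acetic anhydride, CC(=O)OC(C)=O
Why: Acylation under buffered conditions masks the hydroxyl so that the chlorophosphorane of step 8 cannot substitute it; the epoxide is inert to these conditions.

Step 8
Reactants: 12 (1S,3R,4S,6R)-4-ethenyl-4,6-dimethyl-7-oxabicyclo[4.1.0]heptan-3-yl acetate
Product: 13 (1R,2S,4S,5R)-4,5-dichloro-2-ethenyl-2,4-dimethylcyclohexyl acetate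
Conditions: Ph3PCl2, toluene, rt to 80 °C
Reagents that add atoms: dichlorotriphenylphosphorane, ClP(Cl)(c1ccccc1)(c1ccccc1)c1ccccc1
Why: Deoxydichlorination of an epoxide with double inversion: the phosphonium-activated oxirane is opened by chloride at the tertiary C1 anti to oxygen, and the alkoxyphosphonium left on C2 is displaced by chloride with inversion in an Appel-type step. Both chlorines therefore end on the face opposite the former epoxide, cis to each other and to the vinyl group; acetate and vinyl are spectators.

Step 9
Reactants: 13 (1R,2S,4S,5R)-4,5-dichloro-2-ethenyl-2,4-dimethylcyclohexyl acetate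
Product: 14 (1R,2S,4S,5R)-4,5-dichloro-2-ethenyl-2,4-dimethylcyclohexan-1-ol
Conditions: iBu2AlH (2.2 equiv), CH2Cl2, −78 °C
Reagents that add atoms: none
Why: Reductive cleavage of the acetate under non-basic conditions is chosen over methanolysis to spare the tertiary chloride from base-induced elimination; alkyl chlorides are inert to the hydride at this temperature.

Step 10
Reactants: 14 (1R,2S,4S,5R)-4,5-dichloro-2-ethenyl-2,4-dimethylcyclohexan-1-ol
Product: 15 (1S,2S,4R,5S)-2-bromo-4,5-dichloro-1-ethenyl-1,5-dimethylcyclohexane
Conditions: CBr4, PPh3, toluene, rt to 60 °C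
Reagents that add atoms: carbon tetrabromide, BrC(Br)(Br)Br
Why: Appel reaction with inversion: the hydroxyl of 14 is locked axial (both methyl groups equatorial), the arrangement from which hindered secondary alkoxyphosphonium ions are displaced by bromide to give the equatorial bromide, here cis to the vinyl group; C3 is no longer allylic, so the competing elimination is not assisted.

Step 11
Reactants: 15 (1S,2S,4R,5S)-2-bromo-4,5-dichloro-1-ethenyl-1,5-dimethylcyclohexane
Product: 17 (1S,2S,4R,5S)-2-bromo-4,5-dichloro-1,5-dimethylcyclohexane-1-carbaldehyde, via ozonide 16 (not isolated)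
Conditions: O3, CH2Cl2, −78 °C; then Me2S, −78 °C to rt
Reagents that add atoms: ozone, [O-][O+]=O
Why: Ozonolysis of the only remaining alkene with reductive work-up of ozonide 16; alkyl halides are inert to ozone, and the α-quaternary aldehyde can neither epimerise nor lose HBr by an E1cB path.

Step 12
Reactants: 17 (1S,2S,4R,5S)-2-bromo-4,5-dichloro-1,5-dimethylcyclohexane-1-carbaldehyde; 18 bromoform
Product: 19 (1S,2S,4R,5S)-2-bromo-1-[(E)-2-bromoethenyl]-4,5-dichloro-1,5-dimethylcyclohexane
Conditions: CrBr2 (from CrBr3 and LiAlH4), CHBr3, THF, 0 °C to rt
Reagents that add atoms: bromoform (18), BrC(Br)Br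
Why: Takai olefination: the geminal dichromium species formed from bromoform and divalent chromium adds to the aldehyde and eliminates to the (E)-bromoalkene; the bromide salt of chromium avoids chloride exchange into the alkenyl halide, and unactivated alkyl chlorides and the hindered secondary bromide should not be reduced.

## Compound list

1 | methyl 1-methyl-3-oxocyclobutane-1-carboxylate | COC(=O)C1(C)CC(=O)C1 | starting material
2 | lithium (3S)-3-(methoxycarbonyl)-3-methylcyclobut-1-en-1-olate | [Li+].[O-]C1=C[C@@](C)(C(=O)OC)C1 | intermediate (not isolated)
3 | methyl (1S)-1-methyl-3-[(trifluoromethanesulfonyl)oxy]cyclobut-2-ene-1-carboxylate | FC(F)(F)S(=O)(=O)OC1=C[C@@](C)(C(=O)OC)C1 | intermediate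
4 | methylmagnesium bromide | C[Mg]Br | starting material
5 | methyl (1S)-1,3-dimethylcyclobut-2-ene-1-carboxylate | CC1=C[C@@](C)(C(=O)OC)C1 | intermediate
6 | (1S)-1,3-dimethylcyclobut-2-ene-1-carbaldehyde | CC1=C[C@@](C)(C=O)C1 | intermediate
7 | (+)-B-allyldiisopinocampheylborane (isopinocampheyl groups from (−)-α-pinene) | C=CCB([C@H]1C[C@H]2C[C@@H]([C@@H]1C)C2(C)C)[C@H]1C[C@H]2C[C@@H]([C@@H]1C)C2(C)C | starting material
8 | (1R)-1-[(1S)-1,3-dimethylcyclobut-2-en-1-yl]but-3-en-1-yl diisopinocampheylborinate | CC1=C[C@@](C)([C@H](OB([C@H]2C[C@H]3C[C@@H]([C@@H]2C)C3(C)C)[C@H]2C[C@H]3C[C@@H]([C@@H]2C)C3(C)C)CC=C)C1 | intermediate (not isolated)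
9 | (1R)-1-[(1S)-1,3-dimethylcyclobut-2-en-1-yl]but-3-en-1-ol | CC1=C[C@@](C)([C@H](O)CC=C)C1 | intermediate
10 | (1R,6S)-6-ethenyl-4,6-dimethylcyclohex-3-en-1-ol | C1=C(C)C[C@@](C)(C=C)[C@H](O)C1 | intermediate
11 | (1S,3R,4S,6R)-4-ethenyl-4,6-dimethyl-7-oxabicyclo[4.1.0]heptan-3-ol | C[C@@]12C[C@@](C)(C=C)[C@H](O)C[C@@H]1O2 | intermediate
12 | (1S,3R,4S,6R)-4-ethenyl-4,6-dimethyl-7-oxabicyclo[4.1.0]heptan-3-yl acetate | C[C@@]12C[C@@](C)(C=C)[C@H](OC(C)=O)C[C@@H]1O2 | intermediate
13 | (1R,2S,4S,5R)-4,5-dichloro-2-ethenyl-2,4-dimethylcyclohexyl acetate | C[C@]1(Cl)C[C@@](C)(C=C)[C@H](OC(C)=O)C[C@H]1Cl | intermediate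
14 | (1R,2S,4S,5R)-4,5-dichloro-2-ethenyl-2,4-dimethylcyclohexan-1-ol | C[C@]1(Cl)C[C@@](C)(C=C)[C@H](O)C[C@H]1Cl | intermediate
15 | (1S,2S,4R,5S)-2-bromo-4,5-dichloro-1-ethenyl-1,5-dimethylcyclohexane | C[C@]1(Cl)C[C@@](C)(C=C)[C@@H](Br)C[C@H]1Cl | intermediate
16 | 3-[(1S,2S,4R,5S)-2-bromo-4,5-dichloro-1,5-dimethylcyclohexyl]-1,2,4-trioxolane (both epimers at the trioxolane carbon) | C[C@]1(Cl)C[C@@](C)(C2OCOO2)[C@@H](Br)C[C@H]1Cl | intermediate (not isolated)
17 | (1S,2S,4R,5S)-2-bromo-4,5-dichloro-1,5-dimethylcyclohexane-1-carbaldehyde | C[C@]1(Cl)C[C@@](C)(C=O)[C@@H](Br)C[C@H]1Cl | intermediate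
18 | bromoform | BrC(Br)Br | starting material
19 | (1S,2S,4R,5S)-2-bromo-1-[(E)-2-bromoethenyl]-4,5-dichloro-1,5-dimethylcyclohexane | C[C@]1(Cl)C[C@@](C)(/C=C/Br)[C@@H](Br)C[C@H]1Cl | target

## Step count and least certain steps

Total: 12 steps. Longest linear sequence: 12 steps (1 to 19).

**Step 5 (key step).** The most likely failure is closure of the tethered alkylidene on the near cyclobutene carbon (fused five-membered mode). A related failure is opening of the cyclobutene by a methylidene carrier before the side chain has engaged, after which closure onto the freed vinyl group gives a cyclopentene. Both arise because the wanted closure has to bridge the four-membered ring. Fallback, from 5 back to 10: the four-membered ring is opened oxidatively before any second alkene is present, and the six-membered ring is closed by ordinary ring-closing metathesis while the future vinyl carbon is held as an acetal. Ozonolysis of 5 (O3, CH2Cl2, −78 °C; Me2S) passes through the ozonide methyl (5S)-1,5-dimethyl-2,3,7-trioxabicyclo[2.2.1]heptane-5-carboxylate F1 and gives the keto aldehyde methyl (2S)-2-formyl-2-methyl-4-oxopentanoate F2. Selective acetalisation of the aldehyde (HC(OMe)3, MeOH, pyridinium tosylate) gives methyl (2S)-2-(dimethoxymethyl)-2-methyl-4-oxopentanoate F3, and Wittig methylenation of the ketone gives methyl (2S)-2-(dimethoxymethyl)-2,4-dimethylpent-4-enoate F4. Reduction with iBu2AlH gives (2R)-2-(dimethoxymethyl)-2,4-dimethylpent-4-enal F5. Allylboration with 7 as in step 4, through the diisopinocampheylborinate ester F6, gives (4R,5R)-5-(dimethoxymethyl)-5,7-dimethylocta-1,7-dien-4-ol F7, in which only the allyl and methallyl alkenes can meet. Ring-closing metathesis with the second-generation Grubbs catalyst gives (1R,6R)-6-(dimethoxymethyl)-4,6-dimethylcyclohex-3-en-1-ol F8. Mild acid hydrolysis to (1R,6R)-6-hydroxy-1,3-dimethylcyclohex-3-ene-1-carbaldehyde F9 and non-basic methylenation (Zn, CH2Br2, TiCl4) return 10.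

**Step 1.** The two enantiotopic methylene groups may be poorly distinguished, because methyl and methoxycarbonyl differ little in size and the base must also choose a face of the ring; in addition, the cyclobutanone enolate may self-condense. Fallback, from 1 back to 9: the ketone is converted without asymmetric induction (Tf2O, 2,6-di-tert-butyl-4-methylpyridine) into racemic methyl 1-methyl-3-[(trifluoromethanesulfonyl)oxy]cyclobut-2-ene-1-carboxylate F10. This is methylated as in step 2 to racemic methyl 1,3-dimethylcyclobut-2-ene-1-carboxylate F11 and reduced as in step 3 to racemic 1,3-dimethylcyclobut-2-ene-1-carbaldehyde F12. Allylboration with 7 then serves as the resolving step. Reagent control gives the (R)-carbinol from both aldehyde enantiomers, through borinate 8 and the diastereomeric diisopinocampheylborinate ester F13, so that 9 forms together with (1R)-1-[(1R)-1,3-dimethylcyclobut-2-en-1-yl]but-3-en-1-ol F14, and the two are separated by chromatography. Half of the material is given up in exchange for independence from the chiral base.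

**Step 8.** Once the C1–O bond loosens, the tertiary centre may be lost by elimination or by a hydride or alkyl shift; chloride must enter at C1 syn to the axial vinyl group. The second displacement at C2, next to the new tertiary chloride, may be slow, or may proceed with retention through participation of the neighbouring chlorine. Fallback, from 12 back to 13: ring opening and substitution are separated. Anhydrous HCl in Et2O at low temperature opens the epoxide at C1 to the chlorohydrin (1R,2S,4S,5S)-4-chloro-2-ethenyl-5-hydroxy-2,4-dimethylcyclohexyl acetate F15, which is isolated. Its axial hydroxyl is converted (ClCH2SO2Cl, pyridine) into the chloromethanesulfonate (1R,2S,4S,5S)-4-chloro-5-{[(chloromethyl)sulfonyl]oxy}-2-ethenyl-2,4-dimethylcyclohexyl acetate F16. This leaving group is less prone to ionise than a phosphonium ion and is displaced with inversion by LiCl in DMF to give 13.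

**Step 10.** Bimolecular displacement at a carbon flanked by the quaternary C5 may be too slow, so that elimination toward C3 or a 1,2-shift of the anti-periplanar vinyl group takes over. Fallback, from 9 back to 15: the substitution is moved ahead of ring formation. There the four-membered ring ties back two of the three substituents on the quaternary carbon and leaves the carbinol carbon more open than in 14. Appel bromination of 9 (CBr4, PPh3) with inversion gives (3S)-3-[(1S)-1-bromobut-3-en-1-yl]-1,3-dimethylcyclobut-1-ene F17. Ring-rearrangement metathesis as in step 5 gives (4S,5S)-4-bromo-5-ethenyl-1,5-dimethylcyclohex-1-ene F18. Epoxidation with 3-chloroperbenzoic acid on the face away from bromine and the vinyl group gives (1R,3S,4S,6S)-4-bromo-3-ethenyl-1,3-dimethyl-7-oxabicyclo[4.1.0]heptane F19, and Ph3PCl2 as in step 8 converts it into 15. The price is the loss of the directing hydroxyl, so the facial selectivity of the epoxidation rests on sterics alone.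

## Further compounds

F1 | step 5 | methyl (5S)-1,5-dimethyl-2,3,7-trioxabicyclo[2.2.1]heptane-5-carboxylate (both bridgehead diastereomers) | CC12C[C@](C)(C(=O)OC)C(OO1)O2
F2 | step 5 | methyl (2S)-2-formyl-2-methyl-4-oxopentanoate | CC(=O)C[C@](C)(C(=O)OC)C=O
F3 | step 5 | methyl (2S)-2-(dimethoxymethyl)-2-methyl-4-oxopentanoate | CC(=O)C[C@](C)(C(=O)OC)C(OC)OC
F4 | step 5 | methyl (2S)-2-(dimethoxymethyl)-2,4-dimethylpent-4-enoate | C=C(C)C[C@](C)(C(=O)OC)C(OC)OC
F5 | step 5 | (2R)-2-(dimethoxymethyl)-2,4-dimethylpent-4-enal | C=C(C)C[C@](C)(C=O)C(OC)OC
F6 | step 5 | (4R,5R)-5-(dimethoxymethyl)-5,7-dimethylocta-1,7-dien-4-yl diisopinocampheylborinate | C=C(C)C[C@](C)([C@H](OB([C@H]1C[C@H]2C[C@@H]([C@@H]1C)C2(C)C)[C@H]1C[C@H]2C[C@@H]([C@@H]1C)C2(C)C)CC=C)C(OC)OC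
F7 | step 5 | (4R,5R)-5-(dimethoxymethyl)-5,7-dimethylocta-1,7-dien-4-ol | C=C(C)C[C@](C)([C@H](O)CC=C)C(OC)OC
F8 | step 5 | (1R,6R)-6-(dimethoxymethyl)-4,6-dimethylcyclohex-3-en-1-ol | C1=C(C)C[C@@](C)(C(OC)OC)[C@H](O)C1
F9 | step 5 | (1R,6R)-6-hydroxy-1,3-dimethylcyclohex-3-ene-1-carbaldehyde | C1=C(C)C[C@@](C)(C=O)[C@H](O)C1
F10 | step 1 | racemic methyl 1-methyl-3-[(trifluoromethanesulfonyl)oxy]cyclobut-2-ene-1-carboxylate | COC(=O)C1(C)CC(OS(=O)(=O)C(F)(F)F)=C1
F11 | step 1 | racemic methyl 1,3-dimethylcyclobut-2-ene-1-carboxylate | CC1=CC(C)(C(=O)OC)C1
F12 | step 1 | racemic 1,3-dimethylcyclobut-2-ene-1-carbaldehyde | CC1=CC(C)(C=O)C1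
F13 | step 1 | (1R)-1-[(1R)-1,3-dimethylcyclobut-2-en-1-yl]but-3-en-1-yl diisopinocampheylborinate | CC1=C[C@](C)([C@H](OB([C@H]2C[C@H]3C[C@@H]([C@@H]2C)C3(C)C)[C@H]2C[C@H]3C[C@@H]([C@@H]2C)C3(C)C)CC=C)C1
F14 | step 1 | (1R)-1-[(1R)-1,3-dimethylcyclobut-2-en-1-yl]but-3-en-1-ol | CC1=C[C@](C)([C@H](O)CC=C)C1
F15 | step 8 | (1R,2S,4S,5S)-4-chloro-2-ethenyl-5-hydroxy-2,4-dimethylcyclohexyl acetate | C[C@]1(Cl)C[C@@](C)(C=C)[C@H](OC(C)=O)C[C@@H]1O
F16 | step 8 | (1R,2S,4S,5S)-4-chloro-5-{[(chloromethyl)sulfonyl]oxy}-2-ethenyl-2,4-dimethylcyclohexyl acetate | C[C@]1(Cl)C[C@@](C)(C=C)[C@H](OC(C)=O)C[C@@H]1OS(=O)(=O)CCl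
F17 | step 10 | (3S)-3-[(1S)-1-bromobut-3-en-1-yl]-1,3-dimethylcyclobut-1-ene | CC1=C[C@@](C)([C@@H](Br)CC=C)C1
F18 | step 10 | (4S,5S)-4-bromo-5-ethenyl-1,5-dimethylcyclohex-1-ene | C1=C(C)C[C@@](C)(C=C)[C@@H](Br)C1
F19 | step 10 | (1R,3S,4S,6S)-4-bromo-3-ethenyl-1,3-dimethyl-7-oxabicyclo[4.1.0]heptane | C[C@@]12C[C@@](C)(C=C)[C@@H](Br)C[C@@H]1O2
A1 | alternative 1 | (1R,6R)-6-{[tert-butyl(dimethyl)silyl]oxymethyl}-8,8-dimethyl-9-oxa-8-silabicyclo[4.3.0]nonan-4-one (cis-fused) | O=C1C[C@]2(CO[Si](C)(C)C(C)(C)C)C[Si](C)(C)O[C@@H]2CC1
A2 | alternative 1 | (4R)-4-{[(bromomethyl)dimethylsilyl]oxy}-3-{[tert-butyl(dimethyl)silyl]oxymethyl}cyclohex-2-en-1-one | O=C1C=C(CO[Si](C)(C)C(C)(C)C)[C@H](O[Si](C)(C)CBr)CC1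
A3 | alternative 2 | (4S,6S)-6-acetyl-4,6-dimethylcyclohex-2-en-1-one | C[C@H]1C[C@@](C)(C(C)=O)C(=O)C=C1
A4 | alternative 2 | 4-acetyl-2,4-dimethyl-5-oxohexanal (racemic) | CC(C=O)CC(C)(C(C)=O)C(C)=O
A5 | alternative 3 | (1R,2S,5S)-1,5-dimethyl-2-[(triisopropylsilyl)oxy]cyclohex-3-ene-1-carbaldehyde | C[C@H]1C[C@@](C)(C=O)[C@@H](O[Si](C(C)C)(C(C)C)C(C)C)C=C1
A6 | alternative 3 | methacrolein | CC(=C)C=O
A7 | alternative 3 | (1E,3E)-1-[(triisopropylsilyl)oxy]penta-1,3-diene | C/C=C/C=C/O[Si](C(C)C)(C(C)C)C(C)C
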